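**Retrosynthetic overview**
- The target is an (R)-α-hydroxydihydrochalcone. The last step is a global desilylation of its bis-TBS ether; before that, the bond between the resorcinol-ring carbon and the ketone carbon is made by an iodine–lithium-exchange-triggered anionic ortho-Fries rearrangement (1,3 O→C acyl shift) of an o-iodoaryl ester.
- Enabling feature: on the 2-hydroxy-4-geranyloxyphenyl ring, the free phenolic oxygen (on C2) sits on the ring carbon directly next to C1, the ring carbon that carries the ketone carbonyl. The acyl carbon can therefore be parked on that oxygen as an aryl ester and handed to the neighbouring ring carbon; the O–acyl bond that breaks leaves the free 2-OH.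
- The ester comes from Steglich coupling of 5-(geranyloxy)-2-iodophenol (from resorcinol monobenzoate by para-iodination, O-geranylation and debenzoylation) with bis-TBS (R)-4-hydroxyphenyllactic acid (from D-tyrosine by retentive diazotisation and silylation).
- The single stereocentre is taken from D-tyrosine and the E-olefin from geranyl bromide. No ring is formed at any stage; both benzene rings are bought.

Key step: step 7

Abbreviations: geranyl = (2E)-3,7-dimethylocta-2,6-dien-1-yl; TBS = tert-butyldimethylsilyl.

**Route**

Step 1
Reactants: 1 resorcinol monobenzoate (3-hydroxyphenyl benzoate)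
Product: 2 5-hydroxy-2-iodophenyl benzoate
Conditions: NIS (1.0 equiv), TsOH·H2O (10 mol %), MeCN, 0 °C → rt, dark
Reagents that add atoms: N-iodosuccinimide, O=C1CCC(=O)N1I
Why: Electrophilic aromatic iodination with acid-activated NIS should be steered by the free OH, the only strong donor, to its para position (which is ortho to the weakly donating benzoyloxy group), and one equivalent of NIS limits di-iodination.

Step 2
Reactants: 2 5-hydroxy-2-iodophenyl benzoate; 3 geranyl bromide
Product: 4 5-(geranyloxy)-2-iodophenyl benzoate
Conditions: K2CO3 (1.5 equiv), acetone, rt → 40 °C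
Reagents that add atoms: none
Why: Williamson etherification (SN2 of the phenolate on the primary allylic bromide) should give the aryl geranyl ether with the E geometry of 3 untouched, the aryl benzoate being stable to anhydrous carbonate in acetone.

Step 3
Reactants: 4 5-(geranyloxy)-2-iodophenyl benzoate
Product: 5 5-(geranyloxy)-2-iodophenol
Conditions: pyrrolidine (3 equiv), THF, rt; dilute aq. citric acid wash
Reagents that add atoms: none
Why: Aminolysis of the activated aryl ester by a nucleophilic secondary amine should free the phenol ortho to iodine under conditions that leave the allylic ether, the aryl iodide and both olefins alone.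

Step 4
Reactants: 6 D-tyrosine
Product: 9 (R)-2-hydroxy-3-(4-hydroxyphenyl)propanoic acid, via diazonium carboxylate 7 (not isolated), via α-lactone 8 (not isolated)
Conditions: NaNO2 (1.5 equiv), 1 M aq. H2SO4, 0 °C → rt
Reagents that add atoms: water, O
Why: Diazotisation and hydrolysis of an α-amino acid (hydroxy-de-amination) proceeds with overall retention, since the carboxylate displaces N2 from 7 with inversion to give α-lactone 8 and water opens 8 at the alkyl carbon with a second inversion, so the (R) centre of D-tyrosine becomes the (R) carbinol of the target.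

Step 5
Reactants: 9 (R)-2-hydroxy-3-(4-hydroxyphenyl)propanoic acid
Product: 11 (R)-2-(tert-butyldimethylsilyloxy)-3-[4-(tert-butyldimethylsilyloxy)phenyl]propanoic acid, via tris-silyl ester 10 (not isolated)
Conditions: TBSCl (3.3 equiv), imidazole (7 equiv), DMF, rt; then AcOH–THF–H2O (3:1:1), rt
Reagents that add atoms: tert-butyldimethylsilyl chloride, CC(C)(C)[Si](C)(C)Cl
Why: Exhaustive silylation under Corey conditions followed by selective hydrolysis of the much more labile silyl ester should leave the aryl and secondary TBS ethers in place, and the stereocentre is not involved.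

Step 6
Reactants: 5 5-(geranyloxy)-2-iodophenol; 11 (R)-2-(tert-butyldimethylsilyloxy)-3-[4-(tert-butyldimethylsilyloxy)phenyl]propanoic acid
Product: 12 5-(geranyloxy)-2-iodophenyl (R)-2-(tert-butyldimethylsilyloxy)-3-[4-(tert-butyldimethylsilyloxy)phenyl]propanoate
Conditions: DCC (1.2 equiv), DMAP (10 mol %), CH2Cl2, 0 °C → rt
Reagents that add atoms: none
Why: Steglich esterification (carbodiimide activation, DMAP acyl transfer) should join the ortho-substituted phenol and the α-silyloxy acid under nearly neutral conditions at which an α-silyloxy acyl group holds its configuration.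

Step 7
Reactants: 12 5-(geranyloxy)-2-iodophenyl (R)-2-(tert-butyldimethylsilyloxy)-3-[4-(tert-butyldimethylsilyloxy)phenyl]propanoate
Product: 15 (R)-2-(tert-butyldimethylsilyloxy)-3-[4-(tert-butyldimethylsilyloxy)phenyl]-1-[4-(geranyloxy)-2-hydroxyphenyl]propan-1-one, via aryllithium 13 (not isolated), via lithium phenolate 14 (not isolated)
Conditions: n-BuLi (1.05 equiv), THF–Et2O, −100 → −78 °C; then AcOH (1.2 equiv), −78 °C
Reagents that add atoms: none
Why: n-BuLi should exchange the iodine of 12 at −100 °C faster than it adds to the ester, and the resulting aryllithium 13, whose carbanion lies ortho to the acyloxy oxygen, attacks its own ester carbonyl through a four-centre transition structure with cleavage of the aryl O–C(=O) bond, a 1,3 O→C acyl shift that ends in the chelated lithium phenolate 14. The closest known reaction type is the metal–halogen-exchange-induced anionic ortho-Fries rearrangement of o-halophenyl esters to o-hydroxyaryl ketones. No ring is closed and no stereocentre is created; the ester oxygen is a tether that the same step cuts, so it reappears as the free 2-OH of the target and nothing has to be removed afterwards. The (R) centre next to the migrating carbonyl is a spectator, because exchange and intramolecular acyl transfer should outrun α-deprotonation at −100 °C and the ketone stays as the weakly basic chelated phenolate 14 until the cold acetic acid quench. The step needs regioselectivity, which the iodine secures by fixing the carbanion at the carbon ortho to the ester oxygen and para to the geranyloxy group (not at the carbon between the two oxygens), and mono-acylation, which the intramolecular delivery secures because no aryllithium is left once the ketone exists.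

Step 8
Reactants: 15 (R)-2-(tert-butyldimethylsilyloxy)-3-[4-(tert-butyldimethylsilyloxy)phenyl]-1-[4-(geranyloxy)-2-hydroxyphenyl]propan-1-one
Product: 16 (R)-1-[4-(geranyloxy)-2-hydroxyphenyl]-2-hydroxy-3-(4-hydroxyphenyl)propan-1-one (CNP0159413.1)
Conditions: HF·pyridine (excess), pyridine, THF, 0 °C → rt
Reagents that add atoms: none
Why: Fluoride cleavage of both Si–O bonds with pyridine-buffered HF·pyridine is weakly acidic and non-basic, so the α-ketol centre should not enolise and the allylic aryl ether and the olefins should survive.

**Compound list**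

1 | resorcinol monobenzoate (3-hydroxyphenyl benzoate) | O=C(Oc1cccc(O)c1)c1ccccc1 | starting material
2 | 5-hydroxy-2-iodophenyl benzoate | O=C(Oc1cc(O)ccc1I)c1ccccc1 | intermediate
3 | geranyl bromide ((2E)-1-bromo-3,7-dimethylocta-2,6-diene) | CC(C)=CCC/C(C)=C/CBr | starting material
4 | 5-(geranyloxy)-2-iodophenyl benzoate | CC(C)=CCC/C(C)=C/COc1ccc(I)c(OC(=O)c2ccccc2)c1 | intermediate
5 | 5-(geranyloxy)-2-iodophenol | CC(C)=CCC/C(C)=C/COc1ccc(I)c(O)c1 | intermediate
6 | D-tyrosine ((R)-2-amino-3-(4-hydroxyphenyl)propanoic acid) | N[C@H](Cc1ccc(O)cc1)C(=O)O | starting material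
7 | (R)-1-carboxylato-2-(4-hydroxyphenyl)ethanediazonium (diazonium carboxylate) | N#[N+][C@H](Cc1ccc(O)cc1)C(=O)[O-] | intermediate
8 | (S)-3-(4-hydroxybenzyl)oxiran-2-one (α-lactone) | O=C1O[C@H]1Cc1ccc(O)cc1 | intermediate
9 | (R)-2-hydroxy-3-(4-hydroxyphenyl)propanoic acid | O[C@H](Cc1ccc(O)cc1)C(=O)O | intermediate
10 | tert-butyldimethylsilyl (R)-2-(tert-butyldimethylsilyloxy)-3-[4-(tert-butyldimethylsilyloxy)phenyl]propanoate | CC(C)(C)[Si](C)(C)O[C@H](Cc1ccc(O[Si](C)(C)C(C)(C)C)cc1)C(=O)O[Si](C)(C)C(C)(C)C | intermediate
11 | (R)-2-(tert-butyldimethylsilyloxy)-3-[4-(tert-butyldimethylsilyloxy)phenyl]propanoic acid | CC(C)(C)[Si](C)(C)O[C@H](Cc1ccc(O[Si](C)(C)C(C)(C)C)cc1)C(=O)O | intermediate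
12 | 5-(geranyloxy)-2-iodophenyl (R)-2-(tert-butyldimethylsilyloxy)-3-[4-(tert-butyldimethylsilyloxy)phenyl]propanoate | CC(C)=CCC/C(C)=C/COc1ccc(I)c(OC(=O)[C@H](O[Si](C)(C)C(C)(C)C)Cc2ccc(O[Si](C)(C)C(C)(C)C)cc2)c1 | intermediate
13 | aryllithium: the 2-lithio analogue of 12 (Li in place of I) | CC(C)=CCC/C(C)=C/COc1ccc([Li])c(OC(=O)[C@H](O[Si](C)(C)C(C)(C)C)Cc2ccc(O[Si](C)(C)C(C)(C)C)cc2)c1 | intermediate
14 | lithium phenolate of ketone 15 | CC(C)=CCC/C(C)=C/COc1ccc(C(=O)[C@H](O[Si](C)(C)C(C)(C)C)Cc2ccc(O[Si](C)(C)C(C)(C)C)cc2)c(O[Li])c1 | intermediate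
15 | (R)-2-(tert-butyldimethylsilyloxy)-3-[4-(tert-butyldimethylsilyloxy)phenyl]-1-[4-(geranyloxy)-2-hydroxyphenyl]propan-1-one | CC(C)=CCC/C(C)=C/COc1ccc(C(=O)[C@H](O[Si](C)(C)C(C)(C)C)Cc2ccc(O[Si](C)(C)C(C)(C)C)cc2)c(O)c1 | intermediate
16 | (R)-1-[4-(geranyloxy)-2-hydroxyphenyl]-2-hydroxy-3-(4-hydroxyphenyl)propan-1-one (CNP0159413.1) | CC(C)=CCC/C(C)=C/COc1ccc(C(=O)[C@H](O)Cc2ccc(O)cc2)c(O)c1 | target

**Step count and risks**

Total step count: 8. Longest linear sequence: 6 steps (steps 1, 2, 3, 6, 7, 8); the acid branch (steps 4, 5) joins at step 6.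

Steps most likely to fail:

1. Step 7. What may go wrong: deprotonation at the α-carbon of the aryl ester (by n-BuLi, or by the aryllithium through a six-membered transition state) would expel the phenolate as a ketene forms and erase the configuration; butyl addition to the ester could also compete with the exchange. The fallback sets out from 5 and 11 and comes back at 15; it gives up the tether for an untethered acylation. Acid 11 would be converted (MeNHOMe·HCl, EDC·HCl, HOBt, N-methylmorpholine, CH2Cl2) into the Weinreb amide (R)-2-(tert-butyldimethylsilyloxy)-3-[4-(tert-butyldimethylsilyloxy)phenyl]-N-methoxy-N-methylpropanamide F1. Iodophenol 5 would be treated with n-BuLi (2.1 equiv, THF, −78 °C; O–H deprotonation, then I/Li exchange) to give lithium 5-(geranyloxy)-2-lithiophenolate F2. F2 should add once to F1, whose N,O-chelated adduct holds until work-up, and aqueous NH4Cl should then release 15.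

2. Step 1. What may go wrong: poor regioselectivity (attack ortho instead of para to the free OH) or over-iodination of the still activated ring. The fallback sets out from 1 and comes back at 5; it moves the iodination behind the geranylation and relies on phenolate-directed ortho-iodination. Compound 1 would be alkylated with 3 (K2CO3, acetone) to 3-(geranyloxy)phenyl benzoate F3, and pyrrolidine in THF would free 3-(geranyloxy)phenol F4. Iodination of the phenolate of F4 (I2, NaHCO3, THF–H2O, 0 °C) should go mainly ortho to the phenolate oxygen and para to the alkoxy group, as is usual for 3-alkoxyphenols, and much faster than any reaction of the trisubstituted olefins, to give 5.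

3. Step 6. What may go wrong: slow acylation of the ortho-iodophenol with diversion of the activated acid to the N-acylurea, and partial loss of configuration through a ketene from the DMAP-activated acyl species. The fallback sets out from 11 and 5 and comes back at 12; it uses a pre-formed acid chloride and phenolate with no amine present. Acid 11 would be converted with 1-chloro-N,N,2-trimethylprop-1-en-1-amine (CH2Cl2, 0 °C, neutral) into (R)-2-(tert-butyldimethylsilyloxy)-3-[4-(tert-butyldimethylsilyloxy)phenyl]propanoyl chloride F5. Phenol 5 would be converted with NaH (THF, 0 °C) into sodium 5-(geranyloxy)-2-iodophenolate F6. Combining F5 and F6 at −78 → 0 °C should give 12.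

Further compounds
F1 | step 7 | (R)-2-(tert-butyldimethylsilyloxy)-3-[4-(tert-butyldimethylsilyloxy)phenyl]-N-methoxy-N-methylpropanamide | CON(C)C(=O)[C@H](O[Si](C)(C)C(C)(C)C)Cc1ccc(O[Si](C)(C)C(C)(C)C)cc1
F2 | step 7 | lithium 5-(geranyloxy)-2-lithiophenolate | CC(C)=CCC/C(C)=C/COc1ccc([Li])c(O[Li])c1
F3 | step 1 | 3-(geranyloxy)phenyl benzoate | CC(C)=CCC/C(C)=C/COc1cccc(OC(=O)c2ccccc2)c1
F4 | step 1 | 3-(geranyloxy)phenol | CC(C)=CCC/C(C)=C/COc1cccc(O)c1
F5 | step 6 | (R)-2-(tert-butyldimethylsilyloxy)-3-[4-(tert-butyldimethylsilyloxy)phenyl]propanoyl chloride | CC(C)(C)[Si](C)(C)O[C@H](Cc1ccc(O[Si](C)(C)C(C)(C)C)cc1)C(=O)Cl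
F6 | step 6 | sodium 5-(geranyloxy)-2-iodophenolate | CC(C)=CCC/C(C)=C/COc1ccc(I)c([O-])c1.[Na+]
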